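The plan rests on cutting the two phenolic C–O bonds at C2 and C6 of ring A, the carbons that flank the C1 ketone. Both oxygens travel as fluorines: these acidify the ring-A hydrogens for four site-selective lithiations, and once the diaryl ketone is in place they become ortho-activated leaving groups. In one operation sodium 2-(trimethylsilyl)ethoxide replaces both fluorides by addition–elimination, with no ring formed. The precursor is the 2,6-difluoro-4-methoxy-3,5-diprenyl benzophenone whose ring-B phenol already carries the same 2-(trimethylsilyl)ethyl ether, so that one fluoride treatment, with no acid near an ortho-prenyl phenol, frees all three hydroxyls.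

Key step: step 8

Remark: the target has no stereocentre and both alkenes end in two methyl groups, so no configuration has to be set. The only stereocentre on the way, the carbinol carbon of 16, is formed racemic and removed by oxidation.

Remark: the ring-B phenol is carried as a 2-(trimethylsilyl)ethyl ether and not as an acetal. An acid-labile group would have to be removed while free phenols sit next to prenyl groups, which is where acid-induced chroman formation is to be expected.

Step 1
Reactants: 1 3,5-difluoroanisole
Product: 3 (2,6-difluoro-4-methoxyphenyl)trimethylsilane, via aryllithium 2 (not isolated)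
Conditions: n-BuLi (1.05 equiv), THF, –78 °C; TMSCl (1.2 equiv), –78 °C → rt
Reagents that add atoms: chlorotrimethylsilane, C[Si](C)(C)Cl
Why: Directed ortho-lithiation with silyl quench: the hydrogen between the two fluorines is the most acidic of 1, so it is removed selectively below the temperature of LiF loss, and the silyl group then blocks the future ketone carbon.

Step 2
Reactants: 3 (2,6-difluoro-4-methoxyphenyl)trimethylsilane; 4 1-bromo-3-methylbut-2-ene
Product: 7 [2,6-difluoro-4-methoxy-3-(3-methylbut-2-enyl)phenyl]trimethylsilane, via aryllithium 5 (not isolated), via arylcopper 6 (not isolated)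
Conditions: sec-BuLi (1.1 equiv), THF, –78 °C; CuBr·SMe2 (1.1 equiv), –78 °C; 4 (1.3 equiv), –78 → 0 °C
Reagents that add atoms: none
Why: Directed ortho-lithiation followed by copper-mediated allylic substitution: with the position between the fluorines blocked, the two equivalent hydrogens flanked by F and OMe are the only acidic sites, and the arylcopper species should couple with the primary allylic bromide at its unsubstituted terminus to give the linear prenyl group without aryne formation.

Step 3
Reactants: 7 [2,6-difluoro-4-methoxy-3-(3-methylbut-2-enyl)phenyl]trimethylsilane; 4 1-bromo-3-methylbut-2-ene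
Product: 10 [2,6-difluoro-4-methoxy-3,5-bis(3-methylbut-2-enyl)phenyl]trimethylsilane, via aryllithium 8 (not isolated), via arylcopper 9 (not isolated)
Conditions: sec-BuLi (1.1 equiv), THF, –78 °C; CuBr·SMe2 (1.1 equiv), –78 °C; 4 (1.3 equiv), –78 → 0 °C
Reagents that add atoms: none
Why: The same ortho-lithiation and copper-mediated prenylation on the one remaining ring hydrogen, whose kinetic acidity (ortho F, ortho OMe, para F) should outrun removal of a benzylic–allylic proton at –78 °C.

Step 4
Reactants: 10 [2,6-difluoro-4-methoxy-3,5-bis(3-methylbut-2-enyl)phenyl]trimethylsilane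
Product: 11 1,5-difluoro-3-methoxy-2,4-bis(3-methylbut-2-enyl)benzene
Conditions: TBAF·3H2O (1.2 equiv), THF, 25 °C
Reagents that add atoms: none
Why: Fluoride-induced protodesilylation: fluoride adds to silicon, the aryl group leaves because its developing carbanion is stabilised by two ortho fluorines and is protonated by water, and ethers, C–F bonds and alkenes are untouched.

Step 5
Reactants: 12 3-hydroxybenzaldehyde; 13 2-(trimethylsilyl)ethanol
Product: 14 3-[2-(trimethylsilyl)ethoxy]benzaldehyde
Conditions: PPh3 (1.3 equiv), DIAD (1.3 equiv), THF, 0 °C → rt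
Reagents that add atoms: none
Why: Mitsunobu etherification of a phenol with a primary alcohol, which leaves the aldehyde alone and gives an aryl ether that is stable to organolithiums, oxidants and alkoxides.

Step 6
Reactants: 11 1,5-difluoro-3-methoxy-2,4-bis(3-methylbut-2-enyl)benzene; 14 3-[2-(trimethylsilyl)ethoxy]benzaldehyde
Product: 16 [2,6-difluoro-4-methoxy-3,5-bis(3-methylbut-2-enyl)phenyl]{3-[2-(trimethylsilyl)ethoxy]phenyl}methanol (racemic), via aryllithium 15 (not isolated)
Conditions: n-BuLi (1.05 equiv), THF, –78 °C; 14 (1.1 equiv), –78 → –30 °C; H2O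
Reagents that add atoms: none
Why: Ortho-lithiation at the freed position between the two fluorines (the most acidic C–H of 11) and 1,2-addition of the aryllithium to the non-enolisable aldehyde, which should give the diaryl carbinol as a racemate whose stereocentre is removed in step 7.

Step 7
Reactants: 16 [2,6-difluoro-4-methoxy-3,5-bis(3-methylbut-2-enyl)phenyl]{3-[2-(trimethylsilyl)ethoxy]phenyl}methanol
Product: 17 [2,6-difluoro-4-methoxy-3,5-bis(3-methylbut-2-enyl)phenyl]{3-[2-(trimethylsilyl)ethoxy]phenyl}methanone
Conditions: Dess–Martin periodinane (1.3 equiv), CH2Cl2, 0 °C → rt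
Reagents that add atoms: none
Why: Dess–Martin oxidation of a doubly benzylic secondary alcohol to the ketone under near-neutral conditions that leave the trisubstituted alkenes, the aryl fluorides and the silylethyl ether alone.

Step 8
Reactants: 17 [2,6-difluoro-4-methoxy-3,5-bis(3-methylbut-2-enyl)phenyl]{3-[2-(trimethylsilyl)ethoxy]phenyl}methanone; 13 2-(trimethylsilyl)ethanol
Product: 20 {4-methoxy-3,5-bis(3-methylbut-2-enyl)-2,6-bis[2-(trimethylsilyl)ethoxy]phenyl}{3-[2-(trimethylsilyl)ethoxy]phenyl}methanone, via sodium 2-(trimethylsilyl)ethoxide 18 (not isolated), via monofluoro monoether 19 (not isolated)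
Conditions: 13 (4 equiv), NaH (3.5 equiv), THF, 0 °C; then 17, THF–DMPU, 25 → 60 °C
Reagents that add atoms: none
Why: Nucleophilic aromatic substitution by addition–elimination: the alkoxide adds to C2, the charge of the Meisenheimer anion is spread over C1, C3 and C5 and from C1 into the carbonyl group, fluoride is expelled, and the same sequence then takes place at C6 through monoether 19. The closest known reaction type is the displacement of fluoride ortho to a diaryl ketone by alkoxides, as used for 2-alkoxybenzophenones and xanthone precursors. No ring is closed and no stereocentre is formed. Site selectivity comes from the substrate, since only C2 and C6 carry a leaving group, both ortho to the ketone, while the C4 methoxy group is meta to the reacting carbons and is no leaving group under these conditions. Each exchange gives a neutral ether and not a phenoxide, so ring A stays uncharged after the first exchange, but the twisted carbonyl and the new alkoxy group slow the second one, which is why a dipolar aprotic cosolvent and mild heating are used. Selectivity against attack at the carbonyl (reversible hemiketal formation followed by loss of ring A as an aryl anion) relies on strictly anhydrous alkoxide, a small excess of alcohol over NaH, and the fact that every fluoride replaced makes that aryl anion a poorer leaving group.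

Step 9
Reactants: 20 {4-methoxy-3,5-bis(3-methylbut-2-enyl)-2,6-bis[2-(trimethylsilyl)ethoxy]phenyl}{3-[2-(trimethylsilyl)ethoxy]phenyl}methanone
Product: 21 [2,6-dihydroxy-4-methoxy-3,5-bis(3-methylbut-2-enyl)phenyl](3-hydroxyphenyl)methanone (CNP0425861.0)
Conditions: CsF (6 equiv), DMF, 80 °C; then AcOH (3.5 equiv), 0 °C
Reagents that add atoms: none
Why: Fluoride-induced fragmentation of aryl 2-(trimethylsilyl)ethyl ethers (attack at silicon, loss of ethylene and aryloxide), in which the two ring-A aryloxides leave easily because of the ortho ketone, the ring-B ether needs the higher temperature, and the prenyl groups and the methyl ether are inert to fluoride and to the acetic acid quench.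

Compound list
1 | 3,5-difluoroanisole | COc1cc(F)cc(F)c1 | starting material
2 | (2,6-difluoro-4-methoxyphenyl)lithium | [Li]c1c(F)cc(OC)cc1F | intermediate (not isolated)
3 | (2,6-difluoro-4-methoxyphenyl)trimethylsilane | COc1cc(F)c([Si](C)(C)C)c(F)c1 | intermediate
4 | 1-bromo-3-methylbut-2-ene (prenyl bromide) | CC(C)=CCBr | starting material
5 | [2,4-difluoro-6-methoxy-3-(trimethylsilyl)phenyl]lithium | COc1cc(F)c([Si](C)(C)C)c(F)c1[Li] | intermediate (not isolated)
6 | [2,4-difluoro-6-methoxy-3-(trimethylsilyl)phenyl]copper | COc1cc(F)c([Si](C)(C)C)c(F)c1[Cu] | intermediate (not isolated)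
7 | [2,6-difluoro-4-methoxy-3-(3-methylbut-2-enyl)phenyl]trimethylsilane | COc1cc(F)c([Si](C)(C)C)c(F)c1CC=C(C)C | intermediate
8 | [2,4-difluoro-6-methoxy-5-(3-methylbut-2-enyl)-3-(trimethylsilyl)phenyl]lithium | COc1c([Li])c(F)c([Si](C)(C)C)c(F)c1CC=C(C)C | intermediate (not isolated)
9 | [2,4-difluoro-6-methoxy-5-(3-methylbut-2-enyl)-3-(trimethylsilyl)phenyl]copper | COc1c([Cu])c(F)c([Si](C)(C)C)c(F)c1CC=C(C)C | intermediate (not isolated)
10 | [2,6-difluoro-4-methoxy-3,5-bis(3-methylbut-2-enyl)phenyl]trimethylsilane | COc1c(CC=C(C)C)c(F)c([Si](C)(C)C)c(F)c1CC=C(C)C | intermediate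
11 | 1,5-difluoro-3-methoxy-2,4-bis(3-methylbut-2-enyl)benzene | COc1c(CC=C(C)C)c(F)cc(F)c1CC=C(C)C | intermediate
12 | 3-hydroxybenzaldehyde | O=Cc1cccc(O)c1 | starting material
13 | 2-(trimethylsilyl)ethanol | OCC[Si](C)(C)C | starting material
14 | 3-[2-(trimethylsilyl)ethoxy]benzaldehyde | O=Cc1cccc(OCC[Si](C)(C)C)c1 | intermediate
15 | [2,6-difluoro-4-methoxy-3,5-bis(3-methylbut-2-enyl)phenyl]lithium | COc1c(CC=C(C)C)c(F)c([Li])c(F)c1CC=C(C)C | intermediate (not isolated)
16 | [2,6-difluoro-4-methoxy-3,5-bis(3-methylbut-2-enyl)phenyl]{3-[2-(trimethylsilyl)ethoxy]phenyl}methanol, racemic | COc1c(CC=C(C)C)c(F)c(C(O)c2cccc(OCC[Si](C)(C)C)c2)c(F)c1CC=C(C)C | intermediate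
17 | [2,6-difluoro-4-methoxy-3,5-bis(3-methylbut-2-enyl)phenyl]{3-[2-(trimethylsilyl)ethoxy]phenyl}methanone | COc1c(CC=C(C)C)c(F)c(C(=O)c2cccc(OCC[Si](C)(C)C)c2)c(F)c1CC=C(C)C | intermediate (key-step precursor)
18 | sodium 2-(trimethylsilyl)ethoxide | [Na+].[O-]CC[Si](C)(C)C | intermediate (not isolated)
19 | {2-fluoro-4-methoxy-3,5-bis(3-methylbut-2-enyl)-6-[2-(trimethylsilyl)ethoxy]phenyl}{3-[2-(trimethylsilyl)ethoxy]phenyl}methanone | COc1c(CC=C(C)C)c(F)c(C(=O)c2cccc(OCC[Si](C)(C)C)c2)c(OCC[Si](C)(C)C)c1CC=C(C)C | intermediate (not isolated)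
20 | {4-methoxy-3,5-bis(3-methylbut-2-enyl)-2,6-bis[2-(trimethylsilyl)ethoxy]phenyl}{3-[2-(trimethylsilyl)ethoxy]phenyl}methanone | COc1c(CC=C(C)C)c(OCC[Si](C)(C)C)c(C(=O)c2cccc(OCC[Si](C)(C)C)c2)c(OCC[Si](C)(C)C)c1CC=C(C)C | intermediate (key-step product)
21 | [2,6-dihydroxy-4-methoxy-3,5-bis(3-methylbut-2-enyl)phenyl](3-hydroxyphenyl)methanone | COc1c(CC=C(C)C)c(O)c(C(=O)c2cccc(O)c2)c(O)c1CC=C(C)C | target

Total step count: 9 steps.
Longest linear sequence: 8 steps (1, 2, 3, 4, 6, 7, 8, 9); step 5 is a one-step side branch.

Steps most likely to fail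

Step 8 (key step). Several processes may interfere:
- The exchange may stop after the first fluoride, because the twisted carbonyl activates C6 only weakly once C2 carries an alkoxy group.
- The alkoxide may add to the carbonyl and the adduct may fragment with loss of ring A.
- The β-silyl alkoxide may itself break down to ethylene and silanolate on prolonged heating.
- The prenyl double bonds may migrate into conjugation under base.

The fallback sets out from aryllithium 15 and returns at 20. It moves the exchange to the aldehyde oxidation level, where the carbonyl lies in the plane of ring A and activates both fluorines fully at lower temperature. 15 is quenched with DMF to give 2,6-difluoro-4-methoxy-3,5-bis(3-methylbut-2-enyl)benzaldehyde F1. Alkoxide 18 in THF at 0–25 °C should exchange both fluorides through 2-fluoro-4-methoxy-3,5-bis(3-methylbut-2-enyl)-6-[2-(trimethylsilyl)ethoxy]benzaldehyde F2 to give 4-methoxy-3,5-bis(3-methylbut-2-enyl)-2,6-bis[2-(trimethylsilyl)ethoxy]benzaldehyde F3. Commercial 3-bromophenol (Oc1cccc(Br)c1) is etherified with 13 under Mitsunobu conditions to 1-bromo-3-[2-(trimethylsilyl)ethoxy]benzene F4, and magnesium in THF converts it into {3-[2-(trimethylsilyl)ethoxy]phenyl}magnesium bromide F5. Addition of F5 to F3 gives racemic {4-methoxy-3,5-bis(3-methylbut-2-enyl)-2,6-bis[2-(trimethylsilyl)ethoxy]phenyl}{3-[2-(trimethylsilyl)ethoxy]phenyl}methanol F6, and Dess–Martin oxidation of F6 gives 20.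

Step 3. A benzylic–allylic proton of the first prenyl group may be removed in competition with the ring hydrogen, or metalation may be slow beside the methoxy group that is now flanked on both sides; either would give mixtures.

The fallback sets out from aryllithium 5 and returns at aryllithium 8. It generates the second aryl–metal bond by halogen–lithium exchange instead of deprotonation. 5 is quenched with 1,2-dibromo-1,1,2,2-tetrachloroethane to give (3-bromo-2,6-difluoro-4-methoxyphenyl)trimethylsilane F7. Lithium 2,2,6,6-tetramethylpiperidide at –78 °C removes the last ring hydrogen, while no alkene is yet present, to give [3-bromo-4,6-difluoro-2-methoxy-5-(trimethylsilyl)phenyl]lithium F8. CuBr·SMe2 converts F8 into [3-bromo-4,6-difluoro-2-methoxy-5-(trimethylsilyl)phenyl]copper F9, and 4 gives [3-bromo-2,6-difluoro-4-methoxy-5-(3-methylbut-2-enyl)phenyl]trimethylsilane F10. Bromine–lithium exchange on F10 with t-BuLi (2 equiv) at –78 °C, which is far faster than any deprotonation, delivers 8, and step 3 continues from there to 9 and 10.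

Step 9. Fragmentation of the ring-B ether may be incomplete, since its aryloxide has no ortho carbonyl to stabilise it; forcing conditions and a partly protected product would follow.

The fallback sets out from 12 and aryllithium 15 and returns at the target 21. It carries ring B as an acetal and removes that acetal before any phenol next to a prenyl group is free. 12 is converted with chloromethyl methyl ether and i-Pr2NEt into 3-(methoxymethoxy)benzaldehyde F11. Addition of 15 gives racemic [2,6-difluoro-4-methoxy-3,5-bis(3-methylbut-2-enyl)phenyl][3-(methoxymethoxy)phenyl]methanol F12, and Dess–Martin oxidation gives [2,6-difluoro-4-methoxy-3,5-bis(3-methylbut-2-enyl)phenyl][3-(methoxymethoxy)phenyl]methanone F13. The double exchange with 18 passes through {2-fluoro-4-methoxy-3,5-bis(3-methylbut-2-enyl)-6-[2-(trimethylsilyl)ethoxy]phenyl}[3-(methoxymethoxy)phenyl]methanone F14 and gives {4-methoxy-3,5-bis(3-methylbut-2-enyl)-2,6-bis[2-(trimethylsilyl)ethoxy]phenyl}[3-(methoxymethoxy)phenyl]methanone F15. Dilute HCl in methanol then removes the acetal while both ring-A oxygens are still ethers, giving (3-hydroxyphenyl){4-methoxy-3,5-bis(3-methylbut-2-enyl)-2,6-bis[2-(trimethylsilyl)ethoxy]phenyl}methanone F16. CsF in DMF at moderate temperature then has to cleave only the two ketone-activated ethers of F16 and should give 21.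

Further compounds
F1 | step 8 | 2,6-difluoro-4-methoxy-3,5-bis(3-methylbut-2-enyl)benzaldehyde | COc1c(CC=C(C)C)c(F)c(C=O)c(F)c1CC=C(C)C
F2 | step 8 | 2-fluoro-4-methoxy-3,5-bis(3-methylbut-2-enyl)-6-[2-(trimethylsilyl)ethoxy]benzaldehyde | COc1c(CC=C(C)C)c(F)c(C=O)c(OCC[Si](C)(C)C)c1CC=C(C)C
F3 | step 8 | 4-methoxy-3,5-bis(3-methylbut-2-enyl)-2,6-bis[2-(trimethylsilyl)ethoxy]benzaldehyde | COc1c(CC=C(C)C)c(OCC[Si](C)(C)C)c(C=O)c(OCC[Si](C)(C)C)c1CC=C(C)C
F4 | step 8 | 1-bromo-3-[2-(trimethylsilyl)ethoxy]benzene | C[Si](C)(C)CCOc1cccc(Br)c1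
F5 | step 8 | {3-[2-(trimethylsilyl)ethoxy]phenyl}magnesium bromide | C[Si](C)(C)CCOc1cccc([Mg]Br)c1
F6 | step 8 | {4-methoxy-3,5-bis(3-methylbut-2-enyl)-2,6-bis[2-(trimethylsilyl)ethoxy]phenyl}{3-[2-(trimethylsilyl)ethoxy]phenyl}methanol, racemic | COc1c(CC=C(C)C)c(OCC[Si](C)(C)C)c(C(O)c2cccc(OCC[Si](C)(C)C)c2)c(OCC[Si](C)(C)C)c1CC=C(C)C
F7 | step 3 | (3-bromo-2,6-difluoro-4-methoxyphenyl)trimethylsilane | COc1cc(F)c([Si](C)(C)C)c(F)c1Br
F8 | step 3 | [3-bromo-4,6-difluoro-2-methoxy-5-(trimethylsilyl)phenyl]lithium | COc1c([Li])c(F)c([Si](C)(C)C)c(F)c1Br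
F9 | step 3 | [3-bromo-4,6-difluoro-2-methoxy-5-(trimethylsilyl)phenyl]copper | COc1c([Cu])c(F)c([Si](C)(C)C)c(F)c1Br
F10 | step 3 | [3-bromo-2,6-difluoro-4-methoxy-5-(3-methylbut-2-enyl)phenyl]trimethylsilane | COc1c(CC=C(C)C)c(F)c([Si](C)(C)C)c(F)c1Br
F11 | step 9 | 3-(methoxymethoxy)benzaldehyde | COCOc1cccc(C=O)c1
F12 | step 9 | [2,6-difluoro-4-methoxy-3,5-bis(3-methylbut-2-enyl)phenyl][3-(methoxymethoxy)phenyl]methanol, racemic | COCOc1cccc(C(O)c2c(F)c(CC=C(C)C)c(OC)c(CC=C(C)C)c2F)c1
F13 | step 9 | [2,6-difluoro-4-methoxy-3,5-bis(3-methylbut-2-enyl)phenyl][3-(methoxymethoxy)phenyl]methanone | COCOc1cccc(C(=O)c2c(F)c(CC=C(C)C)c(OC)c(CC=C(C)C)c2F)c1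
F14 | step 9 | {2-fluoro-4-methoxy-3,5-bis(3-methylbut-2-enyl)-6-[2-(trimethylsilyl)ethoxy]phenyl}[3-(methoxymethoxy)phenyl]methanone | COCOc1cccc(C(=O)c2c(F)c(CC=C(C)C)c(OC)c(CC=C(C)C)c2OCC[Si](C)(C)C)c1
F15 | step 9 | {4-methoxy-3,5-bis(3-methylbut-2-enyl)-2,6-bis[2-(trimethylsilyl)ethoxy]phenyl}[3-(methoxymethoxy)phenyl]methanone | COCOc1cccc(C(=O)c2c(OCC[Si](C)(C)C)c(CC=C(C)C)c(OC)c(CC=C(C)C)c2OCC[Si](C)(C)C)c1
F16 | step 9 | (3-hydroxyphenyl){4-methoxy-3,5-bis(3-methylbut-2-enyl)-2,6-bis[2-(trimethylsilyl)ethoxy]phenyl}methanone | Oc1cccc(C(=O)c2c(OCC[Si](C)(C)C)c(CC=C(C)C)c(OC)c(CC=C(C)C)c2OCC[Si](C)(C)C)c1
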